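**Plan**

1. Retrosynthesis: the two benzyl ethers and the C3 formyl group come off first (debenzylation; Vilsmeier–Haack disconnection). Next the C2–CH2O bond is cut (anti-SE2′ of a cyclic allylsilane with formaldehyde). Last, the two aryl–carbon bonds C4–C4a and C1–C8a are cut together ([4+2] of an aryne with a 1-aryl-4-silyl-buta-1,3-diene).
2. Enabling feature: in the fused benzene ring (C4a, C5–C8, C8a) the C4a–C8a edge lies next to the C8 methoxy group, so it is a 3-alkoxyaryne edge of predictable polarisation. The chain C1–C2–C3–C4 on that edge is a buta-1,3-diene whose termini are the two benzylic carbons.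
3. Forward: the aryne precursor (3 steps from a phenol) and the silyl diene (2 steps from O-benzylvanillin) are joined in one operation that closes the only new ring. The Me3Si group on C4 is the helper; it leaves in the next step, which brings in the CH2OH carbon and moves the double bond to C3=C4. Acetate, formyl group and free phenols follow.
4. Stereochemistry: the cycloaddition is suprafacial on an E,E-diene, so C1-aryl and C4-Si come out cis. The C4–Si bond relays this to C2 (electrophile anti to silicon, hence trans to the aryl group). The absolute configuration (1S,2R) comes from a lipase-catalysed acetylation (kinetic resolution, so at most half of the racemic alcohol is used), which is also the step that installs the acetate.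

Key step: step 6

Remark: the cycloadduct and the alcohol made from it are racemates (the enantiomer leading to the target is drawn); the lipase is assumed to acetylate the (1S,2S)-alcohol faster — should it prefer the antipode, the alcohol left over is the wanted one and is acetylated chemically (Ac2O, pyridine) to the same acetate.

**Route**

Step 1
Reactants: 1 4-(benzyloxy)-3-methoxyphenol
Product: 2 4-(benzyloxy)-3-methoxyphenyl N-(propan-2-yl)carbamate
Conditions: i-PrNCO, Et3N (cat.), CH2Cl2, rt
Reagents that add atoms: isopropyl isocyanate, CC(C)N=C=O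
Why: Addition of the phenol O–H across the isocyanate (carbamoylation) gives an N-monoalkyl carbamate that serves as a directed-metalation group and is later cleaved under mild base.

Step 2
Reactants: 2 4-(benzyloxy)-3-methoxyphenyl N-(propan-2-yl)carbamate
Product: 6 4-(benzyloxy)-2-iodo-3-methoxyphenyl N-(propan-2-yl)carbamate, via N-silyl carbamate 3 (not isolated), via aryllithium 4 (not isolated), via N-silyl aryl iodide 5 (not isolated)
Conditions: TBSOTf, TMEDA, Et2O, 0 °C to rt; n-BuLi, TMEDA, −78 °C; I2, THF, −78 °C to rt; aq. NaHSO4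
Reagents that add atoms: iodine, II
Why: Directed ortho-metalation: after in-situ N-silylation the carbamate and the methoxy group together direct lithiation to the ring carbon between them, iodine quenches the aryllithium, and the N–Si bond is hydrolysed in the acidic work-up, the benzyl ether being inert at −78 °C.

Step 3
Reactants: 6 4-(benzyloxy)-2-iodo-3-methoxyphenyl N-(propan-2-yl)carbamate
Product: 8 4-(benzyloxy)-2-iodo-3-methoxyphenyl trifluoromethanesulfonate, via iodophenol 7 (not isolated)
Conditions: Et2NH, DBU, MeCN, 40 °C; then PhNTf2, rt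
Reagents that add atoms: N-phenylbis(trifluoromethanesulfonimide), O=S(=O)(N(c1ccccc1)S(=O)(=O)C(F)(F)F)C(F)(F)F
Why: Base-induced E1cB cleavage of the N-monoalkyl carbamate (the isocyanate is scavenged by Et2NH) frees the phenoxide, which is triflated in the same flask (O-sulfonylation) without touching the aryl iodide.

Step 4
Reactants: 9 4-(benzyloxy)-3-methoxybenzaldehyde
Product: 10 (2E)-3-[4-(benzyloxy)-3-methoxyphenyl]prop-2-enal
Conditions: Ph3P=CHCHO, toluene, 90 °C
Reagents that add atoms: (triphenylphosphoranylidene)acetaldehyde, O=CC=P(c1ccccc1)(c1ccccc1)c1ccccc1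
Why: Wittig reaction with the stabilised formyl ylide gives the E-enal by two-carbon homologation, the ethers being inert.

Step 5
Reactants: 10 (2E)-3-[4-(benzyloxy)-3-methoxyphenyl]prop-2-enal
Product: 11 [(1E,3E)-4-[4-(benzyloxy)-3-methoxyphenyl]buta-1,3-dien-1-yl]trimethylsilane
Conditions: Me3SiCHBr2, CrCl2, THF, rt
Reagents that add atoms: (dibromomethyl)trimethylsilane, C[Si](C)(C)C(Br)Br
Why: Takai olefination: the geminal dichromium reagent formed from Me3SiCHBr2 and CrCl2 adds to the aldehyde and eliminates to the E-alkenylsilane, leaving the existing E double bond untouched.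

Step 6
Reactants: 8 4-(benzyloxy)-2-iodo-3-methoxyphenyl trifluoromethanesulfonate; 11 [(1E,3E)-4-[4-(benzyloxy)-3-methoxyphenyl]buta-1,3-dien-1-yl]trimethylsilane
Product: 14 rac-(1S,4S)-7-(benzyloxy)-1-[4-(benzyloxy)-3-methoxyphenyl]-8-methoxy-4-(trimethylsilyl)-1,4-dihydronaphthalene, via arylmagnesium chloride 12 (not isolated), via aryne 13 (not isolated)
Conditions: Me3SiCH2MgCl, THF, −78 °C to rt (8 in excess)
Reagents that add atoms: none
Why: Iodine–magnesium exchange at the C–I carbon of 8 gives 12, which expels triflate already at −78 °C, and the resulting 3-methoxy-4-benzyloxy aryne 13 is taken up by the s-cis conformer of 11 in a concerted but asynchronous [4+2] cycloaddition that forms C4–C4a and C1–C8a together. The closest known reaction type is the aryne Diels–Alder reaction with acyclic E,E-1,4-disubstituted buta-1,3-dienes, which gives cis-1,4-disubstituted 1,4-dihydronaphthalenes. The one ring that is closed, C1–C2–C3–C4–C4a–C8a, closes by suprafacial–suprafacial ([π4s+π2s]) addition of the in-plane aryne π bond to the two diene termini. C1 and C4 are the new stereocentres: their cis relation is fixed by the E,E geometry of 11 and the suprafacial course, and since nothing chiral is present 14 is racemic (the absolute configuration is settled in step 8). The selectivity needed is the orientation, C4 to the aryne carbon remote from the methoxy group and C1 to the one next to it: the C8 methoxy group polarises the aryne so that its remote carbon is the electrophilic one, and this carbon pairs with C4 of the diene, which has the larger HOMO coefficient (terminus remote from the electron-rich aryl group) and carries the bulky Me3Si group that avoids the methoxy flank. Chemoselectivity is secured by the absence of allylic hydrogens in 11 (no ene reaction) and by the fluoride-free generation of the aryne, which leaves the allylic and benzylic C–Si bond of 14 intact.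

Step 7
Reactants: 14 rac-(1S,4S)-7-(benzyloxy)-1-[4-(benzyloxy)-3-methoxyphenyl]-8-methoxy-4-(trimethylsilyl)-1,4-dihydronaphthalene
Product: 15 rac-[(1S,2S)-7-(benzyloxy)-1-[4-(benzyloxy)-3-methoxyphenyl]-8-methoxy-1,2-dihydronaphthalen-2-yl]methanol
Conditions: (CH2O)n, Me2AlCl, CH2Cl2, −78 to −20 °C; aq. Rochelle salt
Reagents that add atoms: formaldehyde (as paraformaldehyde), C=O
Why: Hosomi–Sakurai-type (silyl-Prins) hydroxymethylation: the formaldehyde–Me2AlCl complex attacks C2 of the allylsilane anti to the pseudoaxial C4–Si bond (anti-SE2′), which is also the face away from the C1 aryl group, so the CH2OH group ends trans to the aryl group while loss of silicon moves the double bond to C3=C4 in conjugation with the fused ring; Me2AlCl also scavenges protons that would cause protodesilylation.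

Step 8
Reactants: 15 rac-[(1S,2S)-7-(benzyloxy)-1-[4-(benzyloxy)-3-methoxyphenyl]-8-methoxy-1,2-dihydronaphthalen-2-yl]methanol
Product: 16 [(1S,2S)-7-(benzyloxy)-1-[4-(benzyloxy)-3-methoxyphenyl]-8-methoxy-1,2-dihydronaphthalen-2-yl]methyl acetate
Conditions: Burkholderia cepacia lipase (immobilised), vinyl acetate, t-BuOMe, 30 °C, stopped near half conversion
Reagents that add atoms: vinyl acetate, C=COC(C)=O
Why: Lipase-catalysed transesterification (enzymatic kinetic resolution by irreversible acyl transfer from vinyl acetate) acetylates the (1S,2S)-alcohol while the (1R,2R)-alcohol stays unchanged and is separated, so the step fixes the absolute configuration and installs the acetate of the target at once.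

Step 9
Reactants: 16 [(1S,2S)-7-(benzyloxy)-1-[4-(benzyloxy)-3-methoxyphenyl]-8-methoxy-1,2-dihydronaphthalen-2-yl]methyl acetate
Product: 18 [(1S,2R)-7-(benzyloxy)-1-[4-(benzyloxy)-3-methoxyphenyl]-3-formyl-8-methoxy-1,2-dihydronaphthalen-2-yl]methyl acetate, via iminium chloride 17 (not isolated)
Conditions: POCl3, DMF, 0 to 60 °C; then aq. NaOAc
Reagents that add atoms: N,N-dimethylformamide, CN(C)C=O; water, O
Why: Vilsmeier–Haack formylation: the chloroiminium ion attacks the styrene β-carbon C3 (the benzylic C4 cation is stabilised by the para benzyloxy group at C7), loss of the C3 proton restores C3=C4 and aqueous hydrolysis of 17 gives the enal, while the acetate, the less nucleophilic dialkoxy rings and the centres C1 and C2 are not touched.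

Step 10
Reactants: 18 [(1S,2R)-7-(benzyloxy)-1-[4-(benzyloxy)-3-methoxyphenyl]-3-formyl-8-methoxy-1,2-dihydronaphthalen-2-yl]methyl acetate
Product: 19 [(1S,2R)-3-formyl-7-hydroxy-1-(4-hydroxy-3-methoxyphenyl)-8-methoxy-1,2-dihydronaphthalen-2-yl]methyl acetate
Conditions: BCl3, C6HMe5, CH2Cl2, −78 °C; then MeOH
Reagents that add atoms: none
Why: Lewis-acid debenzylation of the two aryl benzyl ethers with BCl3 at −78 °C, with pentamethylbenzene trapping the benzyl cations (Friedel–Crafts scavenging), spares the methyl ethers, the acetate, the enal and the C3=C4 bond, none of which would survive hydrogenolysis.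

**Compound list**

1 | 4-(benzyloxy)-3-methoxyphenol | COc1cc(O)ccc1OCc1ccccc1 | starting material
2 | 4-(benzyloxy)-3-methoxyphenyl N-(propan-2-yl)carbamate | COc1cc(OC(=O)NC(C)C)ccc1OCc1ccccc1 | intermediate
3 | 4-(benzyloxy)-3-methoxyphenyl N-(tert-butyldimethylsilyl)-N-(propan-2-yl)carbamate (not isolated) | COc1cc(OC(=O)N(C(C)C)[Si](C)(C)C(C)(C)C)ccc1OCc1ccccc1 | intermediate
4 | 2-lithio derivative of 3, lithium on the ring carbon between the carbamate and the methoxy group (not isolated) | COc1c([Li])c(OC(=O)N(C(C)C)[Si](C)(C)C(C)(C)C)ccc1OCc1ccccc1 | intermediate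
5 | 4-(benzyloxy)-2-iodo-3-methoxyphenyl N-(tert-butyldimethylsilyl)-N-(propan-2-yl)carbamate (not isolated) | COc1c(I)c(OC(=O)N(C(C)C)[Si](C)(C)C(C)(C)C)ccc1OCc1ccccc1 | intermediate
6 | 4-(benzyloxy)-2-iodo-3-methoxyphenyl N-(propan-2-yl)carbamate | COc1c(I)c(OC(=O)NC(C)C)ccc1OCc1ccccc1 | intermediate
7 | 4-(benzyloxy)-2-iodo-3-methoxyphenol (present as its amidinium phenoxide, not isolated) | COc1c(I)c(O)ccc1OCc1ccccc1 | intermediate
8 | 4-(benzyloxy)-2-iodo-3-methoxyphenyl trifluoromethanesulfonate | COc1c(I)c(OS(=O)(=O)C(F)(F)F)ccc1OCc1ccccc1 | intermediate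
9 | 4-(benzyloxy)-3-methoxybenzaldehyde | COc1cc(C=O)ccc1OCc1ccccc1 | starting material
10 | (2E)-3-[4-(benzyloxy)-3-methoxyphenyl]prop-2-enal | COc1cc(/C=C/C=O)ccc1OCc1ccccc1 | intermediate
11 | [(1E,3E)-4-[4-(benzyloxy)-3-methoxyphenyl]buta-1,3-dien-1-yl]trimethylsilane | COc1cc(/C=C/C=C/[Si](C)(C)C)ccc1OCc1ccccc1 | intermediate
12 | [3-(benzyloxy)-2-methoxy-6-(trifluoromethanesulfonyloxy)phenyl]magnesium chloride (not isolated) | COc1c([Mg]Cl)c(OS(=O)(=O)C(F)(F)F)ccc1OCc1ccccc1 | intermediate
13 | 4-(benzyloxy)-3-methoxy-1,2-didehydrobenzene, the aryne (not isolated) | COC1=C(OCc2ccccc2)C=CC#C1 | intermediate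
14 | cis-7-(benzyloxy)-1-[4-(benzyloxy)-3-methoxyphenyl]-8-methoxy-4-(trimethylsilyl)-1,4-dihydronaphthalene, racemic, (1S,4S) enantiomer drawn | COc1cc([C@@H]2C=C[C@H]([Si](C)(C)C)c3ccc(OCc4ccccc4)c(OC)c32)ccc1OCc1ccccc1 | intermediate
15 | trans-{7-(benzyloxy)-1-[4-(benzyloxy)-3-methoxyphenyl]-8-methoxy-1,2-dihydronaphthalen-2-yl}methanol, racemic, (1S,2S) enantiomer drawn | COc1cc([C@H]2c3c(ccc(OCc4ccccc4)c3OC)C=C[C@@H]2CO)ccc1OCc1ccccc1 | intermediate
16 | [(1S,2S)-7-(benzyloxy)-1-[4-(benzyloxy)-3-methoxyphenyl]-8-methoxy-1,2-dihydronaphthalen-2-yl]methyl acetate | COc1cc([C@H]2c3c(ccc(OCc4ccccc4)c3OC)C=C[C@@H]2COC(C)=O)ccc1OCc1ccccc1 | intermediate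
17 | C3-[(dimethyliminio)methyl] derivative of 16, chloride (not isolated) | COc1cc([C@H]2c3c(ccc(OCc4ccccc4)c3OC)C=C(C=[N+](C)C)[C@@H]2COC(C)=O)ccc1OCc1ccccc1.[Cl-] | intermediate
18 | [(1S,2R)-7-(benzyloxy)-1-[4-(benzyloxy)-3-methoxyphenyl]-3-formyl-8-methoxy-1,2-dihydronaphthalen-2-yl]methyl acetate | COc1cc([C@H]2c3c(ccc(OCc4ccccc4)c3OC)C=C(C=O)[C@@H]2COC(C)=O)ccc1OCc1ccccc1 | intermediate
19 | [(1S,2R)-3-formyl-7-hydroxy-1-(4-hydroxy-3-methoxyphenyl)-8-methoxy-1,2-dihydronaphthalen-2-yl]methyl acetate | COc1cc([C@H]2c3c(ccc(O)c3OC)C=C(C=O)[C@@H]2COC(C)=O)ccc1O | target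

**Count and risks**

Total step count: 10. Longest linear sequence: 8 (steps 1, 2, 3, 6, 7, 8, 9, 10).

Step 6. What may go wrong: the aryne adds across the diene in the reverse orientation (aryl-bearing terminus to the carbon remote from the methoxy group), or it is lost to [2+2] addition at a diene double bond. Fallback, setting out from 9 and 8 and returning at 18: aldol condensation of 9 with acetone (aq. NaOH) gives (3E)-4-[4-(benzyloxy)-3-methoxyphenyl]but-3-en-2-one F1. TBSOTf and Et3N convert it into the 2-silyloxy diene tert-butyl({(3E)-4-[4-(benzyloxy)-3-methoxyphenyl]buta-1,3-dien-2-yl}oxy)dimethylsilane F2. Its enol-ether terminus is by far the more nucleophilic end, so the orientation towards aryne 13 (from 8, Me3SiCH2MgCl, THF, −78 °C) follows the firm rule for nucleophiles and 3-alkoxyarynes. The cycloadduct, the racemic silyl enol ether F3, is hydroxymethylated at C2 anti to the aryl group (aq. HCHO, Yb(OTf)3, THF; Mukaiyama aldol) to the trans β-hydroxy ketone F4. This is resolved and acetylated with the lipase as in step 8 to the acetoxy ketone F5, turned into the conjugated enol triflate F6 (Tf2O, 2,6-di-tert-butyl-4-methylpyridine, CH2Cl2) and formylated (Pd(OAc)2, dppp, CO, Et3SiH, Et3N, DMF, 70 °C) to 18.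

Step 7. What may go wrong: protodesilylation of the allylsilane, or a second Prins reaction of the product styrene with the formaldehyde–Lewis acid complex. Fallback, from 14 back to 15: formylation of the allylsilane with Cl2CHOMe and TiCl4 (CH2Cl2, −78 °C; same anti-SE2′ course) and aqueous work-up give the β,γ-unsaturated trans aldehyde F7. Its new centre is α to a carbonyl group and can be equilibrated to the trans isomer if needed. Immediate reduction (NaBH4, MeOH, 0 °C) returns 15.

Step 8. What may go wrong: poor discrimination of the enantiomers by the enzyme at a primary alcohol whose stereocentre is one carbon away, or stalling short of useful conversion. Fallback, from 15 back to 16: racemic 15 is esterified with (S)-2-methoxy-2-phenylacetic acid (DCC, DMAP, CH2Cl2) and the two diastereomeric esters are separated by chromatography or crystallisation. Methanolysis (K2CO3, MeOH) of the (1S,2S)-alcohol (2S)-2-methoxy-2-phenylacetate F8 gives the enantiopure (1S,2S)-alcohol F9, and acetylation (Ac2O, pyridine) gives 16.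

**Further compounds**

F1 | step 6 | (3E)-4-[4-(benzyloxy)-3-methoxyphenyl]but-3-en-2-one | COc1cc(/C=C/C(C)=O)ccc1OCc1ccccc1
F2 | step 6 | tert-butyl({(3E)-4-[4-(benzyloxy)-3-methoxyphenyl]buta-1,3-dien-2-yl}oxy)dimethylsilane | COc1cc(/C=C/C(=C)O[Si](C)(C)C(C)(C)C)ccc1OCc1ccccc1
F3 | step 6 | 7-(benzyloxy)-1-[4-(benzyloxy)-3-methoxyphenyl]-3-[(tert-butyldimethylsilyl)oxy]-8-methoxy-1,4-dihydronaphthalene, racemic, (1S) enantiomer drawn | COc1cc([C@@H]2C=C(O[Si](C)(C)C(C)(C)C)Cc3ccc(OCc4ccccc4)c(OC)c32)ccc1OCc1ccccc1
F4 | step 6 | trans-7-(benzyloxy)-1-[4-(benzyloxy)-3-methoxyphenyl]-2-(hydroxymethyl)-8-methoxy-1,4-dihydronaphthalen-3(2H)-one, racemic, enantiomer leading to the target drawn | COc1cc([C@H]2c3c(ccc(OCc4ccccc4)c3OC)CC(=O)[C@@H]2CO)ccc1OCc1ccccc1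
F5 | step 6 | acetate of F4, single enantiomer | COc1cc([C@H]2c3c(ccc(OCc4ccccc4)c3OC)CC(=O)[C@@H]2COC(C)=O)ccc1OCc1ccccc1
F6 | step 6 | C3 enol trifluoromethanesulfonate of F5 (C3=C4 double bond) | COc1cc([C@H]2c3c(ccc(OCc4ccccc4)c3OC)C=C(OS(=O)(=O)C(F)(F)F)[C@@H]2COC(C)=O)ccc1OCc1ccccc1
F7 | step 7 | trans-7-(benzyloxy)-1-[4-(benzyloxy)-3-methoxyphenyl]-8-methoxy-1,2-dihydronaphthalene-2-carbaldehyde, racemic | COc1cc([C@H]2c3c(ccc(OCc4ccccc4)c3OC)C=C[C@@H]2C=O)ccc1OCc1ccccc1
F8 | step 8 | [(1S,2S)-7-(benzyloxy)-1-[4-(benzyloxy)-3-methoxyphenyl]-8-methoxy-1,2-dihydronaphthalen-2-yl]methyl (2S)-2-methoxy-2-phenylacetate | COc1cc([C@H]2c3c(ccc(OCc4ccccc4)c3OC)C=C[C@@H]2COC(=O)[C@@H](OC)c2ccccc2)ccc1OCc1ccccc1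
F9 | step 8 | [(1S,2S)-7-(benzyloxy)-1-[4-(benzyloxy)-3-methoxyphenyl]-8-methoxy-1,2-dihydronaphthalen-2-yl]methanol, single enantiomer | COc1cc([C@H]2c3c(ccc(OCc4ccccc4)c3OC)C=C[C@@H]2CO)ccc1OCc1ccccc1
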